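**Strategy.** Everything rests on cutting ring B (C1 carries the CH2CH2 chain, C2 the benzylic CH2, C3 and C5 the methoxy groups) at the ring bonds C6–C1 and C4–C5. C1–C4, with the chain, the C2 carbon as a methyl ester and the C3 methoxy group, arrive as C6–C3 of a 6-(arylethyl)-4-methoxy-2-pyranone-5-carboxylate; C5(OMe)–C6 arrive as 1,1-dimethoxyethene. One inverse-demand cycloaddition with loss of CO2 and methanol creates the benzene ring with all four substituents correctly placed. The ester carbon later becomes the benzylic CH2 by aryl Grignard addition to the aldehyde and hydrogenolysis.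

Key step: step 6

Assumption: compounds 10 and 17 are racemic; their stereocentres are removed later and the target is achiral. Compound 6 is drawn as its triketo tautomer although it should be largely enolized.

**Step 1**
Reactants: 1 3-(3-hydroxyphenyl)propanoic acid
Product: 3 3-(3-benzyloxyphenyl)propanoic acid, via benzyl 3-(3-benzyloxyphenyl)propanoate 2 (not isolated)
Conditions: BnBr, K2CO3, DMF, 60 °C; then aq. NaOH, MeOH, 60 °C; HCl work-up
Reagents that add atoms: benzyl bromide BrCc1ccccc1; sodium hydroxide [Na+].[OH-]
Why: Williamson etherification of the phenoxide (with SN2 esterification of the carboxylate) followed by saponification of the benzyl ester in the same pot should leave only the hydroxide-stable aryl benzyl ether.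

**Step 2**
Reactants: 3 3-(3-benzyloxyphenyl)propanoic acid
Product: 4 3-(3-benzyloxyphenyl)propanoyl chloride
Conditions: (COCl)2, cat. DMF, CH2Cl2, 0 °C to rt
Reagents that add atoms: oxalyl chloride O=C(Cl)C(Cl)=O
Why: Acid chloride formation through the Vilsmeier-type chloroiminium intermediate is mild enough to leave the benzyl ether untouched.

**Step 3**
Reactants: 4 3-(3-benzyloxyphenyl)propanoyl chloride; 5 dimethyl 3-oxopentanedioate
Product: 6 dimethyl 2-[3-(3-benzyloxyphenyl)propanoyl]-3-oxopentanedioate
Conditions: MgCl2, pyridine, CH2Cl2, 0 °C to rt; aq. HCl work-up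
Reagents that add atoms: none
Why: Soft enolization gives the chelated magnesium enolate of the β-keto diester, which should undergo Claisen-type C-acylation at one of its two equivalent methylene carbons, the chelate of the tricarbonyl product suppressing O-acylation and a second acylation.

**Step 4**
Reactants: 6 dimethyl 2-[3-(3-benzyloxyphenyl)propanoyl]-3-oxopentanedioate
Product: 7 methyl 6-[2-(3-benzyloxyphenyl)ethyl]-4-hydroxy-2-oxo-2H-pyran-5-carboxylate
Conditions: DBU, toluene, reflux; aq. HCl work-up
Reagents that add atoms: none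
Why: Base-mediated lactonization (intramolecular transesterification) in which the enolate oxygen on the acyl carbon attacks the remote ester in a 6-exo-trig closure, the only ring size open to this triketo diester, and loss of methoxide with enolization should give the 4-hydroxy-2-pyranone as its stable salt.

**Step 5**
Reactants: 7 methyl 6-[2-(3-benzyloxyphenyl)ethyl]-4-hydroxy-2-oxo-2H-pyran-5-carboxylate
Product: 8 methyl 6-[2-(3-benzyloxyphenyl)ethyl]-4-methoxy-2-oxo-2H-pyran-5-carboxylate
Conditions: Me2SO4, K2CO3, acetone, reflux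
Reagents that add atoms: dimethyl sulfate COS(=O)(=O)OC
Why: O-alkylation of the vinylogous acid: the potassium salt of a 4-hydroxy-2-pyranone is methylated by the hard electrophile at the 4-oxygen, which should give the 4-methoxy-2-pyranone and not the 2-methoxy-4-pyranone.

**Step 6**
Reactants: 8 methyl 6-[2-(3-benzyloxyphenyl)ethyl]-4-methoxy-2-oxo-2H-pyran-5-carboxylate; 9 1,1-dimethoxyethene
Product: 12 methyl 2-[2-(3-benzyloxyphenyl)ethyl]-4,6-dimethoxybenzoate, via bicyclic lactone 10 (not isolated), via trimethoxycyclohexadiene ester 11 (not isolated)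
Conditions: 9 (excess), toluene, sealed tube, 120 °C
Reagents that add atoms: none
Why: The nucleophilic CH2 of the ketene acetal attacks pyranone C6, the β-carbon of the unsaturated ester and the terminus of the dienyl lactone, and the dimethoxy-substituted carbon then bonds to pyranone C3, so the two new ring bonds form in an asynchronous inverse-electron-demand [4+2] cycloaddition that gives the 2-oxabicyclo[2.2.2]octenone 10. The closest known reaction type is the Diels–Alder reaction of 5-alkoxycarbonyl-2-pyranones with ketene acetals, which delivers alkoxybenzoates. The one new ring, the six-membered carbocycle, is closed by this cycloaddition and becomes benzene when 10 extrudes CO2 by retro-[4+2] reaction and the resulting diene 11 loses methanol by 1,2-elimination. No stereocentre has to be controlled, since the two bridgehead centres of racemic 10 vanish on aromatization. The step needs regioselectivity, which the matched polarization secures: the C5 ester and the lactone carbonyl make C6 electrophilic while the acetal makes its CH2 nucleophilic, so the new methoxy group ends para to the ester and meta to the methoxy group carried in from the pyranone. The donor methoxy group on pyranone C4 lowers the diene reactivity, which is why excess ketene acetal and heating in a sealed vessel are planned.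

**Step 7**
Reactants: 12 methyl 2-[2-(3-benzyloxyphenyl)ethyl]-4,6-dimethoxybenzoate
Product: 13 [2-[2-(3-benzyloxyphenyl)ethyl]-4,6-dimethoxyphenyl]methanol
Conditions: LiAlH4, THF, 0 °C to reflux; H2O, aq. NaOH work-up
Reagents that add atoms: none
Why: Hydride reduction of an ester with the small, strong donor LiAlH4 should overcome the hindrance of the two ortho substituents, while the aryl methyl and benzyl ethers are inert.

**Step 8**
Reactants: 13 [2-[2-(3-benzyloxyphenyl)ethyl]-4,6-dimethoxyphenyl]methanol
Product: 14 2-[2-(3-benzyloxyphenyl)ethyl]-4,6-dimethoxybenzaldehyde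
Conditions: MnO2 (excess), CH2Cl2, rt
Reagents that add atoms: none
Why: Heterogeneous MnO2 oxidation is selective for benzylic alcohols, stops at the aldehyde and stays neutral, which avoids ionization of the electron-rich dimethoxybenzyl alcohol.

**Step 9**
Reactants: 14 2-[2-(3-benzyloxyphenyl)ethyl]-4,6-dimethoxybenzaldehyde; 15 1-(benzyloxy)-4-bromobenzene
Product: 17 [2-[2-(3-benzyloxyphenyl)ethyl]-4,6-dimethoxyphenyl](4-benzyloxyphenyl)methanol (racemic), via 4-benzyloxyphenylmagnesium bromide 16 (not isolated)
Conditions: 15, Mg, cat. I2, THF, reflux; then 14, THF, 0 °C to rt; aq. NH4Cl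
Reagents that add atoms: none
Why: Grignard 1,2-addition of the arylmagnesium bromide to a non-enolizable aromatic aldehyde should give the diarylcarbinol, whose new stereocentre forms without control as a racemate and is removed in step 10.

**Step 10**
Reactants: 17 [2-[2-(3-benzyloxyphenyl)ethyl]-4,6-dimethoxyphenyl](4-benzyloxyphenyl)methanol
Product: 18 Gymconopin D, 3-[2-[2-(4-hydroxybenzyl)-3,5-dimethoxyphenyl]ethyl]phenol
Conditions: H2 (1 atm), 10% Pd/C (palladium on carbon), EtOAc–AcOH, rt
Reagents that add atoms: none
Why: Catalytic hydrogenolysis should cleave both O-benzyl ethers and, in the same operation, the doubly benzylic C–OH bond, which is activated by the ortho and para methoxy groups of ring B and the para oxygen of ring C, while the CH2CH2 link and the arenes are untouched.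

**Compound list**
1 | 3-(3-hydroxyphenyl)propanoic acid | OC(=O)CCc1cccc(O)c1 | starting material
2 | benzyl 3-(3-benzyloxyphenyl)propanoate | O=C(CCc1cccc(OCc2ccccc2)c1)OCc1ccccc1 | intermediate
3 | 3-(3-benzyloxyphenyl)propanoic acid | OC(=O)CCc1cccc(OCc2ccccc2)c1 | intermediate
4 | 3-(3-benzyloxyphenyl)propanoyl chloride | ClC(=O)CCc1cccc(OCc2ccccc2)c1 | intermediate
5 | dimethyl 3-oxopentanedioate | COC(=O)CC(=O)CC(=O)OC | starting material
6 | dimethyl 2-[3-(3-benzyloxyphenyl)propanoyl]-3-oxopentanedioate (triketo tautomer drawn) | COC(=O)CC(=O)C(C(=O)OC)C(=O)CCc1cccc(OCc2ccccc2)c1 | intermediate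
7 | methyl 6-[2-(3-benzyloxyphenyl)ethyl]-4-hydroxy-2-oxo-2H-pyran-5-carboxylate | COC(=O)C1=C(CCc2cccc(OCc3ccccc3)c2)OC(=O)C=C1O | intermediate
8 | methyl 6-[2-(3-benzyloxyphenyl)ethyl]-4-methoxy-2-oxo-2H-pyran-5-carboxylate | COC(=O)C1=C(CCc2cccc(OCc3ccccc3)c2)OC(=O)C=C1OC | intermediate
9 | 1,1-dimethoxyethene | C=C(OC)OC | starting material
10 | methyl 1-[2-(3-benzyloxyphenyl)ethyl]-5,8,8-trimethoxy-3-oxo-2-oxabicyclo[2.2.2]oct-5-ene-6-carboxylate (racemic; the bicycle fixes the relative configuration of the two bridgeheads) | O=C1OC2(CCc3cccc(OCc4ccccc4)c3)CC(OC)(OC)C1C(OC)=C2C(=O)OC | intermediate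
11 | methyl 2-[2-(3-benzyloxyphenyl)ethyl]-4,4,6-trimethoxycyclohexa-1,5-diene-1-carboxylate | COC(=O)C1=C(CCc2cccc(OCc3ccccc3)c2)CC(OC)(OC)C=C1OC | intermediate
12 | methyl 2-[2-(3-benzyloxyphenyl)ethyl]-4,6-dimethoxybenzoate | COC(=O)c1c(CCc2cccc(OCc3ccccc3)c2)cc(OC)cc1OC | intermediate
13 | [2-[2-(3-benzyloxyphenyl)ethyl]-4,6-dimethoxyphenyl]methanol | OCc1c(CCc2cccc(OCc3ccccc3)c2)cc(OC)cc1OC | intermediate
14 | 2-[2-(3-benzyloxyphenyl)ethyl]-4,6-dimethoxybenzaldehyde | O=Cc1c(CCc2cccc(OCc3ccccc3)c2)cc(OC)cc1OC | intermediate
15 | 1-(benzyloxy)-4-bromobenzene | Brc1ccc(OCc2ccccc2)cc1 | starting material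
16 | 4-benzyloxyphenylmagnesium bromide | Br[Mg]c1ccc(OCc2ccccc2)cc1 | intermediate
17 | [2-[2-(3-benzyloxyphenyl)ethyl]-4,6-dimethoxyphenyl](4-benzyloxyphenyl)methanol (racemic) | COc1cc(CCc2cccc(OCc3ccccc3)c2)c(C(O)c2ccc(OCc3ccccc3)cc2)c(OC)c1 | intermediate
18 | Gymconopin D | COc1cc(CCc2cccc(O)c2)c(Cc2ccc(O)cc2)c(OC)c1 | target

**Step count.** Total: 10 steps. Longest linear sequence: 10 steps (1 to 18); bromoarene 15 enters in step 9.

**Steps most likely to fail**

Step 6. The cycloaddition may be too slow because the methoxy donor on pyranone C4 raises the diene LUMO, and the ketene acetal may oligomerize on prolonged heating. The fallback abandons the pyranone and builds ring B by a biomimetic aldol aromatization; it sets out from acid chloride 4 and returns at benzoate 12.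
- Commercial 2,2,6-trimethyl-4H-1,3-dioxin-4-one would be deprotonated with LiN(SiMe3)2 and C-acetylated with acetyl chloride to give 2,2-dimethyl-6-(2-oxopropyl)-4H-1,3-dioxin-4-one F1.
- The dianion of F1 (LiN(iPr)2, THF, −78 °C) would be acylated at its terminal carbon by 4 to give 6-[6-(3-benzyloxyphenyl)-2,4-dioxohexyl]-2,2-dimethyl-4H-1,3-dioxin-4-one F2.
- Heating F2 in toluene with methanol would release acetone and trap the acylketene as methyl 9-(3-benzyloxyphenyl)-3,5,7-trioxononanoate F3.
- In the same pot, Cs2CO3 and then acid would cyclize F3 by C2-to-C7 aldol condensation and dehydration to methyl 2-[2-(3-benzyloxyphenyl)ethyl]-4,6-dihydroxybenzoate F4.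
- Methylation of both phenols of F4 (Me2SO4, K2CO3, acetone, reflux) would give 12.

Step 4. The delocalized tricarbonyl enolate may fail to close the lactone, or the acyl group may be lost by retro-Claisen cleavage under base. The fallback assembles the pyranone from the other side; it sets out from acid chloride 4 and returns at hydroxypyranone 7.
- 4 would acylate Meldrum's acid (pyridine, CH2Cl2) to give 5-[3-(3-benzyloxyphenyl)-1-hydroxypropylidene]-2,2-dimethyl-1,3-dioxane-4,6-dione F5.
- Refluxing F5 in methanol would give methyl 5-(3-benzyloxyphenyl)-3-oxopentanoate F6 with loss of acetone and CO2.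
- Malonyl dichloride would then C-acylate F6 at the active methylene and close the lactone through the enol oxygen to give 7.

Step 10. Cleavage of the carbinol C–O bond may lag behind debenzylation, or the stabilized diarylmethyl cation may undergo Friedel–Crafts self-condensation on the catalyst in acid. The fallback separates the two events; it sets out from carbinol 17 and returns at target 18.
- Ionic hydrogenation of 17 (Et3SiH, CF3CO2H, CH2Cl2, 0 °C) would give 1-[2-(3-benzyloxyphenyl)ethyl]-2-(4-benzyloxybenzyl)-3,5-dimethoxybenzene F7.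
- Neutral hydrogenolysis of the two benzyl ethers of F7 (H2, Pd/C, EtOAc–MeOH) would give 18.

**Further compounds**
F1 | step 6 | 2,2-dimethyl-6-(2-oxopropyl)-4H-1,3-dioxin-4-one | CC(=O)CC1=CC(=O)OC(C)(C)O1
F2 | step 6 | 6-[6-(3-benzyloxyphenyl)-2,4-dioxohexyl]-2,2-dimethyl-4H-1,3-dioxin-4-one | CC1(C)OC(=O)C=C(CC(=O)CC(=O)CCc2cccc(OCc3ccccc3)c2)O1
F3 | step 6 | methyl 9-(3-benzyloxyphenyl)-3,5,7-trioxononanoate | COC(=O)CC(=O)CC(=O)CC(=O)CCc1cccc(OCc2ccccc2)c1
F4 | step 6 | methyl 2-[2-(3-benzyloxyphenyl)ethyl]-4,6-dihydroxybenzoate | COC(=O)c1c(CCc2cccc(OCc3ccccc3)c2)cc(O)cc1O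
F5 | step 4 | 5-[3-(3-benzyloxyphenyl)-1-hydroxypropylidene]-2,2-dimethyl-1,3-dioxane-4,6-dione | CC1(C)OC(=O)C(=C(O)CCc2cccc(OCc3ccccc3)c2)C(=O)O1
F6 | step 4 | methyl 5-(3-benzyloxyphenyl)-3-oxopentanoate | COC(=O)CC(=O)CCc1cccc(OCc2ccccc2)c1
F7 | step 10 | 1-[2-(3-benzyloxyphenyl)ethyl]-2-(4-benzyloxybenzyl)-3,5-dimethoxybenzene | COc1cc(CCc2cccc(OCc3ccccc3)c2)c(Cc2ccc(OCc3ccccc3)cc2)c(OC)c1
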